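**Strategy**

Ring B (C5–C6–C7–C8–C9–C10, drimane numbering) is opened at C5–C6 and C7–C8, turning its unsubstituted C6–C7 bridge into vinyltriphenylphosphonium bromide. The precursor is a monocyclic ring A diketone: the C5 carbonyl sits between quaternary C4 and C10, and the C9 carbonyl (the later alkylidene carbon) makes C8 the only enolisable position. In one operation the C8 enolate adds to the vinyl group and the resulting ylide olefinates C5, closing ring B. C10 is set beforehand by asymmetric allylation; the C9 ketone then carries the aroyl carbon C11, hydrogenations from the α face set C5 and C8, and chloride capture of a vinyl cation fixes the alkene geometry.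

Key step: step 7

Remark on numbering: drimane numbering is used for the decalin (C4 gem-dimethyl carbon, C5 and C10 ring-fusion carbons, C8 the methyl-bearing methine, C9 the alkylidene carbon, C11 the chlorinated carbon); the quaternary centre is R in compounds 5–13 and S from 14 onwards only because the CIP priorities change.

Assumption: the (R)-configured phosphinooxazoline ligand in step 2 is taken to deliver the (R)-ketone 5, the mirror image of the sense usual for the (S)-ligand with 2-alkylcyclohexanone enol carbonates.

**Route**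

Step 1
Reactants: 1 2,2,6-trimethylcyclohexan-1-one; 2 allyl chloroformate
Product: 4 allyl 2,6,6-trimethylcyclohex-1-en-1-yl carbonate, via lithium enolate 3 (not isolated)
Conditions: LiN(SiMe3)2, THF, 0 °C; then 2, −78 °C to 25 °C
Reagents that add atoms: none
Why: Only C6 of 1 carries an α-hydrogen, and the hindered tetrasubstituted lithium enolate is acylated on oxygen by the chloroformate (enolate O-acylation).

Step 2
Reactants: 4 allyl 2,6,6-trimethylcyclohex-1-en-1-yl carbonate
Product: 5 (2R)-2-allyl-2,6,6-trimethylcyclohexan-1-one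
Conditions: Pd2(dba)3 (2.5 mol%), (R)-4-tert-butyl-2-[2-(diphenylphosphanyl)phenyl]-4,5-dihydro-1,3-oxazole ((R)-t-BuPHOX, 6.25 mol%), THF, 25 °C
Reagents that add atoms: none
Why: Decarboxylative asymmetric allylic alkylation (Tsuji–Trost type), in which zerovalent palladium ionises the allyl carbonate, CO2 is lost and the enolate recombines with the allyl fragment at carbon inside the chiral ligand pocket, which sets the quaternary centre (C10 of the target).

Step 3
Reactants: 5 (2R)-2-allyl-2,6,6-trimethylcyclohexan-1-one
Product: 6 (2R)-2,6,6-trimethyl-2-[(E)-prop-1-en-1-yl]cyclohexan-1-one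
Conditions: RuHCl(CO)(PPh3)3 (5 mol%), toluene, 100 °C
Reagents that add atoms: none
Why: Ruthenium hydride alkene isomerisation (hydrometalation/β-hydride elimination) moves the double bond one position to the more substituted E-propenyl isomer and cannot go further because the next carbon is quaternary.

Step 4
Reactants: 6 (2R)-2,6,6-trimethyl-2-[(E)-prop-1-en-1-yl]cyclohexan-1-one
Product: 8 (1R)-1,3,3-trimethyl-2-oxocyclohexane-1-carbaldehyde, via ozonide 7 (not isolated)
Conditions: O3, CH2Cl2, −78 °C; then PPh3, −78 °C to 25 °C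
Reagents that add atoms: ozone, [O-][O+]=O
Why: Ozonolysis with reductive work-up cleaves the propenyl group so that the carbon on the quaternary centre (future C9) becomes a non-enolisable aldehyde, leaving the stereocentre untouched.

Step 5
Reactants: 8 (1R)-1,3,3-trimethyl-2-oxocyclohexane-1-carbaldehyde
Product: 9 (2R)-2-(1-hydroxypropyl)-2,6,6-trimethylcyclohexan-1-one
Conditions: EtMgBr, Et2O, −78 °C; NH4Cl (aq), −78 °C
Reagents that add atoms: ethylmagnesium bromide, CC[Mg]Br
Why: Grignard addition is chemoselective for the aldehyde over the ketone flanked by two quaternary carbons, the cold quench suppresses retro-aldol cleavage, and the new carbinol centre (either epimer) is oxidised away in step 6.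

Step 6
Reactants: 9 (2R)-2-(1-hydroxypropyl)-2,6,6-trimethylcyclohexan-1-one
Product: 10 (2R)-2,6,6-trimethyl-2-propanoylcyclohexan-1-one
Conditions: Dess–Martin periodinane, CH2Cl2, 0 °C to 25 °C
Reagents that add atoms: none
Why: Dess–Martin oxidation of the secondary alcohol under near-neutral conditions gives the 1,3-diketone, which cannot enolise between its carbonyls, without retro-Claisen cleavage.

Step 7
Reactants: 10 (2R)-2,6,6-trimethyl-2-propanoylcyclohexan-1-one; 11 vinyltriphenylphosphonium bromide
Product: 14 (8aS)-2,5,5,8a-tetramethyl-3,5,6,7,8,8a-hexahydronaphthalen-1(2H)-one, via potassium enolate 12 (not isolated), via phosphonium ylide 13 (not isolated)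
Conditions: KN(SiMe3)2 (1.05 equiv), THF/DMF, −78 °C; 11, −78 °C to 25 °C; then 66 °C
Reagents that add atoms: none
Why: The potassium enolate 12 can form only at C8, because C4 and C10 are quaternary, and it adds in a Michael fashion to the vinylphosphonium salt (C7–C8 bond) to give the non-stabilised ylide 13. The ylide carbon C6 then attacks the C5 carbonyl in an intramolecular Wittig olefination (C5–C6 bond, loss of Ph3P=O), so the salt acts as an ethylene equivalent that is electrophilic at C7 and nucleophilic at C6. The closest known reaction type is the Michael addition/intramolecular Wittig annulation of vinylphosphonium salts with enolates that carry a second carbonyl group. Ring B is closed by 6-exo-trig attack of the ylide on the ketone; attack on the C9 carbonyl would need a four-membered ring and is not expected. The only new stereocentre, C8, is epimerisable and is erased in step 9, while C10 comes unchanged from step 2. The step needs C- rather than O-alkylation of the enolate and olefination of a ketone between two quaternary carbons, which the soft phosphonium acceptor, intramolecularity, the reactive alkyl ylide and heating are expected to secure.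

Step 8
Reactants: 14 (8aS)-2,5,5,8a-tetramethyl-3,5,6,7,8,8a-hexahydronaphthalen-1(2H)-one
Product: 15 (4aS,8aS)-2,5,5,8a-tetramethyl-3,4,4a,5,6,7,8,8a-octahydronaphthalen-1(2H)-one
Conditions: H2 (5 bar), Pd/C (10 wt%), EtOH, 25 °C
Reagents that add atoms: none
Why: Heterogeneous syn-hydrogenation of the trisubstituted C5=C6 alkene from the α face, opposite the axial C10 methyl and the 4β-methyl group, should give the trans-fused decalone (5S), the usual outcome for 4,4,10-trimethyl-Δ5-octalins.

Step 9
Reactants: 15 (4aS,8aS)-2,5,5,8a-tetramethyl-3,4,4a,5,6,7,8,8a-octahydronaphthalen-1(2H)-one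
Product: 17 (4aS,8aS)-2,5,5,8a-tetramethyl-3,4,4a,5,6,7,8,8a-octahydronaphthalen-1-yl trifluoromethanesulfonate, via potassium enolate 16 (not isolated)
Conditions: KN(SiMe3)2, THF, −78 °C; PhNTf2, −78 °C to 0 °C
Reagents that add atoms: N-phenylbis(trifluoromethanesulfonimide), O=S(=O)(N(c1ccccc1)S(=O)(=O)C(F)(F)F)C(F)(F)F
Why: The ketone can enolise only toward C8 (C10 is quaternary), and O-sulfonylation of the enolate gives the tetrasubstituted enol triflate while erasing the C8 centre.

Step 10
Reactants: 18 3-bromo-4-hydroxy-5-methoxybenzaldehyde (5-bromovanillin)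
Product: 20 2-bromo-6-methoxybenzene-1,4-diol, via aryl formate 19 (not isolated)
Conditions: H2O2 (30% aq), NaOH (aq), THF, 0 °C to 25 °C, argon; then HCl (aq)
Reagents that add atoms: hydrogen peroxide, OO
Why: Dakin oxidation, in which hydroperoxide adds to the para-hydroxybenzaldehyde, aryl migration gives formate 19 and hydrolysis in the basic medium leaves the hydroquinone with bromine ortho to the hydroxyl that is flanked by methoxy.

Step 11
Reactants: 20 2-bromo-6-methoxybenzene-1,4-diol
Product: 21 1-bromo-3-methoxy-2,5-bis(methoxymethoxy)benzene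
Conditions: MeOCH2Cl, i-Pr2NEt, CH2Cl2, 0 °C to 40 °C
Reagents that add atoms: chloromethyl methyl ether, COCCl
Why: O-Alkylation of both phenols with the reactive α-chloro ether (Williamson type) gives base-stable acetals that survive the organometallic, enolate and hydrogenation steps.

Step 12
Reactants: 21 1-bromo-3-methoxy-2,5-bis(methoxymethoxy)benzene
Product: 23 tributyl[3-methoxy-2,5-bis(methoxymethoxy)phenyl]stannane, via aryllithium 22 (not isolated)
Conditions: n-BuLi, THF, −78 °C; Bu3SnCl, −78 °C to 0 °C
Reagents that add atoms: tributyltin chloride, CCCC[Sn](Cl)(CCCC)CCCC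
Why: Bromine–lithium exchange is faster than ortho-metalation at −78 °C, and the aryllithium is stannylated at the same carbon.

Step 13
Reactants: 17 (4aS,8aS)-2,5,5,8a-tetramethyl-3,4,4a,5,6,7,8,8a-octahydronaphthalen-1-yl trifluoromethanesulfonate; 23 tributyl[3-methoxy-2,5-bis(methoxymethoxy)phenyl]stannane
Product: 24 [3-methoxy-2,5-bis(methoxymethoxy)phenyl][(4aS,8aS)-2,5,5,8a-tetramethyl-3,4,4a,5,6,7,8,8a-octahydronaphthalen-1-yl]methanone
Conditions: Pd(PPh3)4 (5 mol%), LiCl (3 equiv), CO (3 bar), THF, 65 °C
Reagents that add atoms: carbon monoxide, [C-]#[O+]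
Why: Carbonylative Stille coupling, in which the enol triflate adds oxidatively to zerovalent palladium, CO inserts (favoured for the hindered alkenylpalladium), and transmetalation from tin followed by reductive elimination installs C11 as the aroyl carbonyl.

Step 14
Reactants: 24 [3-methoxy-2,5-bis(methoxymethoxy)phenyl][(4aS,8aS)-2,5,5,8a-tetramethyl-3,4,4a,5,6,7,8,8a-octahydronaphthalen-1-yl]methanone
Product: 25 [3-methoxy-2,5-bis(methoxymethoxy)phenyl][(1S,2S,4aS,8aS)-2,5,5,8a-tetramethyldecahydronaphthalen-1-yl]methanone
Conditions: H2 (60 bar), Pd/C (10 wt%), EtOAc, 50 °C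
Reagents that add atoms: none
Why: Syn-hydrogenation of the tetrasubstituted enone from the α face of the trans-decalin, opposite the axial C10 methyl, should place the C8 methyl β (8S, cis to the C10 methyl) and the aroyl group β at C9, a centre that is removed again in step 15.

Step 15
Reactants: 25 [3-methoxy-2,5-bis(methoxymethoxy)phenyl][(1S,2S,4aS,8aS)-2,5,5,8a-tetramethyldecahydronaphthalen-1-yl]methanone
Product: 27 [3-methoxy-2,5-bis(methoxymethoxy)phenyl][(2S,4aS,8aS)-2,5,5,8a-tetramethyloctahydronaphthalen-1(2H)-ylidene]methyl trifluoromethanesulfonate, via potassium enolate 26 (not isolated)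
Conditions: KN(SiMe3)2, THF, −78 °C to 0 °C; PhNTf2, 0 °C to 25 °C
Reagents that add atoms: N-phenylbis(trifluoromethanesulfonimide), O=S(=O)(N(c1ccccc1)S(=O)(=O)C(F)(F)F)C(F)(F)F
Why: The aryl ketone has a single α-hydrogen (C9–H), so enolate formation and O-triflation are regiodefined, and the enol triflate geometry (either isomer) does not matter because step 16 is stereoconvergent.

Step 16
Reactants: 27 [3-methoxy-2,5-bis(methoxymethoxy)phenyl][(2S,4aS,8aS)-2,5,5,8a-tetramethyloctahydronaphthalen-1(2H)-ylidene]methyl trifluoromethanesulfonate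
Product: 28 1-[(E)-chloro[(2S,4aS,8aS)-2,5,5,8a-tetramethyloctahydronaphthalen-1(2H)-ylidene]methyl]-3-methoxy-2,5-bis(methoxymethoxy)benzene
Conditions: Et4NCl (10 equiv), 2,6-lutidine (2 equiv), (CF3)2CHOH, 50 °C
Reagents that add atoms: tetraethylammonium chloride, CC[N+](CC)(CC)CC.[Cl-]
Why: Vinylic SN1 substitution, in which the α-aryl enol triflate ionises in the strongly ionising, weakly nucleophilic solvent to a linear aryl-stabilised vinyl cation whose vacant in-plane orbital should be attacked by chloride from the C8 side (only H8 lies in that plane) rather than past the equatorial C1 methylene on quaternary C10, so that chlorine ends cis to C8 and the aryl group cis to C10 (E) from either triflate isomer.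

Step 17
Reactants: 28 1-[(E)-chloro[(2S,4aS,8aS)-2,5,5,8a-tetramethyloctahydronaphthalen-1(2H)-ylidene]methyl]-3-methoxy-2,5-bis(methoxymethoxy)benzene
Product: 29 2-[(E)-chloro[(2S,4aS,8aS)-2,5,5,8a-tetramethyloctahydronaphthalen-1(2H)-ylidene]methyl]-6-methoxybenzene-1,4-diol
Conditions: HCl (1.25 M in MeOH), THF, 25 °C, argon
Reagents that add atoms: none
Why: Acid-catalysed acetal exchange with methanol removes both methoxymethyl groups under conditions expected to be too mild to protonate the twisted tetrasubstituted chloroalkene, giving the air-sensitive hydroquinone target.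

**Compound list**

1 | 2,2,6-trimethylcyclohexan-1-one | CC1CCCC(C)(C)C1=O | starting material
2 | allyl chloroformate | C=CCOC(=O)Cl | starting material
3 | lithium 2,6,6-trimethylcyclohex-1-en-1-olate | [Li+].[O-]C1=C(C)CCCC1(C)C | intermediate
4 | allyl 2,6,6-trimethylcyclohex-1-en-1-yl carbonate | C=CCOC(=O)OC1=C(C)CCCC1(C)C | intermediate
5 | (2R)-2-allyl-2,6,6-trimethylcyclohexan-1-one | C=CC[C@@]1(C)CCCC(C)(C)C1=O | intermediate
6 | (2R)-2,6,6-trimethyl-2-[(E)-prop-1-en-1-yl]cyclohexan-1-one | C/C=C/[C@@]1(C)CCCC(C)(C)C1=O | intermediate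
7 | 3-methyl-5-[(1R)-1,3,3-trimethyl-2-oxocyclohexyl]-1,2,4-trioxolane (ozonide) | CC1OOC(O1)[C@@]2(C)CCCC(C)(C)C2=O | intermediate
8 | (1R)-1,3,3-trimethyl-2-oxocyclohexane-1-carbaldehyde | O=C[C@@]1(C)CCCC(C)(C)C1=O | intermediate
9 | (2R)-2-(1-hydroxypropyl)-2,6,6-trimethylcyclohexan-1-one (both carbinol epimers) | CCC(O)[C@@]1(C)CCCC(C)(C)C1=O | intermediate
10 | (2R)-2,6,6-trimethyl-2-propanoylcyclohexan-1-one | CCC(=O)[C@@]1(C)CCCC(C)(C)C1=O | intermediate
11 | vinyltriphenylphosphonium bromide | C=C[P+](c1ccccc1)(c1ccccc1)c1ccccc1.[Br-] | starting material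
12 | potassium 1-[(1R)-1,3,3-trimethyl-2-oxocyclohexyl]prop-1-en-1-olate | CC=C([O-])[C@@]1(C)CCCC(C)(C)C1=O.[K+] | intermediate
13 | (2R)-2,6,6-trimethyl-2-[2-methyl-4-(triphenyl-λ5-phosphanylidene)butanoyl]cyclohexan-1-one | CC(CC=P(c1ccccc1)(c1ccccc1)c1ccccc1)C(=O)[C@@]1(C)CCCC(C)(C)C1=O | intermediate
14 | (8aS)-2,5,5,8a-tetramethyl-3,5,6,7,8,8a-hexahydronaphthalen-1(2H)-one (C2 epimers) | CC1CC=C2C(C)(C)CCC[C@]2(C)C1=O | intermediate
15 | (4aS,8aS)-2,5,5,8a-tetramethyl-3,4,4a,5,6,7,8,8a-octahydronaphthalen-1(2H)-one (C2 epimers) | CC1CC[C@H]2C(C)(C)CCC[C@]2(C)C1=O | intermediate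
16 | potassium (4aS,8aS)-2,5,5,8a-tetramethyl-3,4,4a,5,6,7,8,8a-octahydronaphthalen-1-olate | CC1=C([O-])[C@@]2(C)CCCC(C)(C)[C@@H]2CC1.[K+] | intermediate
17 | (4aS,8aS)-2,5,5,8a-tetramethyl-3,4,4a,5,6,7,8,8a-octahydronaphthalen-1-yl trifluoromethanesulfonate | CC1=C(OS(=O)(=O)C(F)(F)F)[C@@]2(C)CCCC(C)(C)[C@@H]2CC1 | intermediate
18 | 3-bromo-4-hydroxy-5-methoxybenzaldehyde (5-bromovanillin) | COc1cc(C=O)cc(Br)c1O | starting material
19 | 3-bromo-4-hydroxy-5-methoxyphenyl formate | COc1cc(OC=O)cc(Br)c1O | intermediate
20 | 2-bromo-6-methoxybenzene-1,4-diol | COc1cc(O)cc(Br)c1O | intermediate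
21 | 1-bromo-3-methoxy-2,5-bis(methoxymethoxy)benzene | COCOc1cc(Br)c(OCOC)c(OC)c1 | intermediate
22 | [3-methoxy-2,5-bis(methoxymethoxy)phenyl]lithium | [Li]c1cc(OCOC)cc(OC)c1OCOC | intermediate
23 | tributyl[3-methoxy-2,5-bis(methoxymethoxy)phenyl]stannane | CCCC[Sn](CCCC)(CCCC)c1cc(OCOC)cc(OC)c1OCOC | intermediate
24 | [3-methoxy-2,5-bis(methoxymethoxy)phenyl][(4aS,8aS)-2,5,5,8a-tetramethyl-3,4,4a,5,6,7,8,8a-octahydronaphthalen-1-yl]methanone | CC1=C(C(=O)c2cc(OCOC)cc(OC)c2OCOC)[C@@]2(C)CCCC(C)(C)[C@@H]2CC1 | intermediate
25 | [3-methoxy-2,5-bis(methoxymethoxy)phenyl][(1S,2S,4aS,8aS)-2,5,5,8a-tetramethyldecahydronaphthalen-1-yl]methanone | C[C@H]1CC[C@H]2C(C)(C)CCC[C@]2(C)[C@H]1C(=O)c1cc(OCOC)cc(OC)c1OCOC | intermediate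
26 | potassium [3-methoxy-2,5-bis(methoxymethoxy)phenyl][(2S,4aS,8aS)-2,5,5,8a-tetramethyloctahydronaphthalen-1(2H)-ylidene]methanolate | C[C@H]1CC[C@H]2C(C)(C)CCC[C@]2(C)C1=C([O-])c1cc(OCOC)cc(OC)c1OCOC.[K+] | intermediate
27 | [3-methoxy-2,5-bis(methoxymethoxy)phenyl][(2S,4aS,8aS)-2,5,5,8a-tetramethyloctahydronaphthalen-1(2H)-ylidene]methyl trifluoromethanesulfonate (either alkene geometry) | C[C@H]1CC[C@H]2C(C)(C)CCC[C@]2(C)C1=C(OS(=O)(=O)C(F)(F)F)c1cc(OCOC)cc(OC)c1OCOC | intermediate
28 | 1-[(E)-chloro[(2S,4aS,8aS)-2,5,5,8a-tetramethyloctahydronaphthalen-1(2H)-ylidene]methyl]-3-methoxy-2,5-bis(methoxymethoxy)benzene | C[C@H]1CC[C@H]2C(C)(C)CCC[C@]2(C)/C1=C(/Cl)c1cc(OCOC)cc(OC)c1OCOC | intermediate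
29 | 2-[(E)-chloro[(2S,4aS,8aS)-2,5,5,8a-tetramethyloctahydronaphthalen-1(2H)-ylidene]methyl]-6-methoxybenzene-1,4-diol | C[C@H]1CC[C@H]2C(C)(C)CCC[C@]2(C)/C1=C(/Cl)c1cc(O)cc(OC)c1O | target

**Step count**

Total: 17 steps. Longest linear sequence: 14 steps (steps 1–9 and 13–17, from 1). The arylstannane branch (steps 10–12, from 18) is 3 steps and joins in step 13.

**Steps most likely to fail**

Step 7. The ylide may fail to engage the C5 carbonyl, because oxaphosphetane formation at a ketone between two quaternary carbons is slow, so that the reaction stops at the Michael adduct or the diketone suffers retro-Claisen cleavage. The fallback sets out from 10 and builds the two bonds one after the other. The potassium enolate of 10 is alkylated at C8 with allyl bromide to give (2R)-2,6,6-trimethyl-2-(2-methylpent-4-enoyl)cyclohexan-1-one F1. Ozonolysis of the terminal alkene (O3, then PPh3) gives the keto aldehyde 3-methyl-4-oxo-4-[(1R)-1,3,3-trimethyl-2-oxocyclohexyl]butanal F2. Intramolecular McMurry coupling of the aldehyde with the C5 ketone (TiCl3(DME)1.5, Zn(Cu), DME, reflux, high dilution; low-valent titanium tolerates hindered ketones, and only the six-membered closure is feasible) then comes back to the route at 14.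

Step 14. Hydrogen uptake at the tetrasubstituted, twisted C8=C9 enone may stall, facial selectivity at C8 may be eroded by alkene migration on the catalyst, or the aryl ketone may be over-reduced. The fallback sets out from 24 and uses a radical hydrogen-atom-transfer conjugate reduction instead of surface hydrogenation (Mn(dpm)3 cat., PhSiH3, t-BuOOH, i-PrOH, 25 °C). The metal hydride should deliver a hydrogen atom to C8 from the open α face, and the resulting C9 radical is reduced and protonated. It comes back to the route at 25 without new intermediates.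

Step 16. Ionisation may be too slow with the twisted alkoxyaryl donor, capture by solvent may compete with chloride, or the geometry may erode through re-ionisation of the product. The fallback sets out from 27 and replaces ionisation by nickel-catalysed halogen exchange of the enol triflate (Ni(cod)2 cat., LiCl, DMA/THF, 25 °C). This runs through an alkenylnickel intermediate formed by oxidative addition to zerovalent nickel, in which the bulky metal fragment should likewise prefer the C8 side. It comes back to the route at 28, and any minor geometric isomer would be removed by chromatography.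

Further compounds
F1 | step 7 | (2R)-2,6,6-trimethyl-2-(2-methylpent-4-enoyl)cyclohexan-1-one | C=CCC(C)C(=O)[C@@]1(C)CCCC(C)(C)C1=O
F2 | step 7 | 3-methyl-4-oxo-4-[(1R)-1,3,3-trimethyl-2-oxocyclohexyl]butanal | O=CCC(C)C(=O)[C@@]1(C)CCCC(C)(C)C1=O
F0 | step 14 | none | none
F0 | step 16 | none | none
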